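Does the north-east run, charged like the north run at a later stage, keep pace with it, and how far has a repeat of the north charge gone after 11 min?

the same everywhere: free catalyst 0.00120 M

| flask | substrate | coupling partner | target | time |
|---|---|---|---|---|
| north | 0.600 M | 1.80 M |  |  |
| north-east | 0.360 M | 1.56 M |  |  |
| south | 0.600 M | 1.80 M | 0.300 M |  |
| south-east | 0.600 M | 1.80 M |  | 11 min |

- north run (time / min: [target] / M): 0.15: 0.0183; 0.47: 0.0574; 0.90: 0.1097; 1.4: 0.1679; 2.0: 0.2363; 2.7: 0.3106; 3.5: 0.3759; 4.3: 0.4371
- north-east run (time / min: [target] / M): 0.15: 0.0175; 0.47: 0.0499; 0.90: 0.0940; 1.4: 0.1454; 2.0: 0.1942; 2.7: 0.2425; 3.5: 0.2820; 4.3: 0.3117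
- south run (time / min: [target] / M): 0.15: 0.3179; 0.47: 0.3554; 0.90: 0.4075; 1.4: 0.4674; 2.0: 0.5262; 2.7: 0.5946; 3.5: 0.6610; 4.3: 0.7136

(each reading ± 0.002 M)

- the north-east run starts with 0.240 M less of substrate and of coupling partner than the north run, and with no target. Compared where both hold the same amount of substrate, once fifteen percent of what the north-east run was charged with has turned into target, is the north-east run faster, slower or alike (within a tenth)?
- target in the south-east run at 11 min, as a share of the substrate charged

- Overall: substrate + coupling partner -> target, with free catalyst as catalyst.
- Constant volume, constant temperature.
- The analysis sees a species whether free or bound.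
- "The second partner" is coupling partner.

Chords through the readings give rates without any integration. Around c(substrate) of 0.304 M the north-east run makes target at 0.102 M/min, and around 0.294 M the north run makes it at 0.0931 M/min. Their ratio, the rate ratio at near-equal substrate, in which time has dropped out, is 1.10, a reading just inside a tenth, so the runs count as alike.

The south run, at the same age and similar c(substrate) but with more target, stands at 0.966 of the north rate. That reading leaves age and target both open as causes of the gap, and this reckoning takes age as a working assumption. Dividing ln of the ratio by the age difference of 2.23 min gives a working ageing rate, the fractional loss of catalyst activity (deactivation) per minute, assumed constant: 0.0412 /min.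

The last north chord gives a tail constant, rate over c(substrate), of 0.395 /min. Letting it decay at that assumed rate from 4.30 min to 11 min leaves an estimated 0.0167 M of substrate, which is 97.2% conversion.

The forecast, reading “mild product inhibition”, says alike and 98.5% (from 96% to 99.6%), the same verdict but a higher share than this reckoning.

The south-east run gives 96.7%, and the north-east run is alike.

    free catalyst + substrate ⇌ catalyst-substrate complex, settled at all times (0.9650 /M)
    catalyst-substrate complex + coupling partner ⇌ ternary complex, settled at all times (5.430 /M)
    ternary complex → target + free catalyst (133.8 /min)
    free catalyst + target → spent catalyst + target (0.6300 /M/min)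

At the stated point the north-east rate over the north rate is 1.1, beside the chord ratio of 1.10; a value beyond a tenth would have made the north-east run faster. The same kind of ratio, the south run over the north run where each has made the same amount of target, is 1.0, lower than the north-east chord ratio.

The numbers in the tables are calculated for an exercise, noise included.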